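The 14-membered carbocycle (C1 bears isopropenyl; ketones at C3, C6, C10; the oxolanone oxygen bridges C5 and C8; C12=C13 enoate) is disconnected at the C3 carbonyl carbon, which sits between two methylenes, C2 next to stereocentre C1 and C4 next to oxolane carbon C5. In one flask 1,3-dithiane is alkylated by a C2 iodide (C1, C13, C14) and then by a C4 triflate on the preformed oxolane (C5–C10), forming C2–C3 and C3–C4 with all stereocentres in place; C3 stays a non-enolisable thioketal, so the β-oxygen at C5 cannot be expelled. Barbier allylation and ring-closing metathesis then add C11–C12 and close the ring before C3 is unmasked.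

Key step: step 15

Remark: C6 is carried as a silyl ether and C13 as a dimethyl acetal until after the union; the C6 configuration of 13–29 is inconsequential because C6 ends as a carbonyl; stereodescriptors given with C-numbers use the macrocycle numbering above; TBS = tert-butyldimethylsilyl, TBDPS = tert-butyldiphenylsilyl.

Step 1
Reactants: 1 3-methylbut-2-enoic acid; 2 (R)-4-benzyl-1,3-oxazolidin-2-one
Product: 4 (R)-4-benzyl-3-(3-methylbut-2-enoyl)-1,3-oxazolidin-2-one, via mixed pivalic anhydride 3 (not isolated)
Conditions: t-BuCOCl, Et3N, THF, −20 °C; then LiCl, 2, → rt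
Reagents that add atoms: none
Why: Acylation of the oxazolidinone by the in situ mixed anhydride under LiCl/Et3N activation (mixed-anhydride N-acylation) should load the enoic acid without conjugate addition or migration of the double bond.

Step 2
Reactants: 4 (R)-4-benzyl-3-(3-methylbut-2-enoyl)-1,3-oxazolidin-2-one; 5 tert-butyl bromoacetate
Product: 7 tert-butyl (3R)-3-{[(4R)-4-benzyl-2-oxo-1,3-oxazolidin-3-yl]carbonyl}-4-methylpent-4-enoate, via sodium dienolate 6 (not isolated)
Conditions: NaN(SiMe3)2, THF, −78 °C; then 5, −78 → −40 °C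
Reagents that add atoms: none
Why: γ-Deprotonation gives the chelated Z-dienolate 6, which the reactive α-bromo ester alkylates at the α-carbon on the face away from the benzyl group (auxiliary-controlled deconjugative enolate alkylation), so that C1 is set as R in 7 and the isopropenyl group is unveiled at the same time.

Step 3
Reactants: 7 alkylated imide
Product: 8 tert-butyl (3R)-3-(hydroxymethyl)-4-methylpent-4-enoate
Conditions: LiBH4, MeOH (1 equiv), Et2O, 0 °C
Reagents that add atoms: none
Why: Hydride attacks the activated exocyclic imide carbonyl far faster than the hindered tert-butyl ester (reductive cleavage of the auxiliary with LiBH4), which should give the C2 alcohol with C1 untouched and return auxiliary 2.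

Step 4
Reactants: 8 hydroxy ester
Product: 9 tert-butyl (3R)-3-(iodomethyl)-4-methylpent-4-enoate
Conditions: I2, PPh3, imidazole, CH2Cl2, 0 °C, dark
Reagents that add atoms: iodine, II
Why: Appel-type iodination of the primary alcohol proceeds by SN2 displacement of the oxyphosphonium ion at a CH2 group, and running it cold should outpace lactonisation onto the tert-butyl ester.

Step 5
Reactants: 9 iodo ester
Product: 10 (3R)-3-(iodomethyl)-4-methylpent-4-enal
Conditions: i-Bu2AlH (1.1 equiv), CH2Cl2, −78 °C; MeOH, then aq. KNaC4H4O6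
Reagents that add atoms: none
Why: Partial reduction of the ester by i-Bu2AlH stops at the aldehyde because the tetrahedral aluminium alkoxide survives at −78 °C until work-up, and the alkyl iodide and alkene are inert to this hydride.

Step 6
Reactants: 10 iodo aldehyde
Product: 11 fragment 1: (3R)-3-(iodomethyl)-5,5-dimethoxy-2-methylpent-1-ene
Conditions: HC(OMe)3, PPTS (cat.), MeOH, rt
Reagents that add atoms: trimethyl orthoformate, COC(OC)OC
Why: Acid-catalysed acetalisation driven by the orthoformate masks C13 as a dimethyl acetal that is inert to organolithium bases yet is removable later without touching silyl ethers or the thioketal.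

Step 7
Reactants: 12 2-deoxy-L-ribose
Product: 13 2-deoxy-L-ribono-1,4-lactone
Conditions: Br2, H2O, rt, dark
Reagents that add atoms: none
Why: Bromine-water oxidation of the aldose hemiacetal gives the five-membered lactone and leaves the two carbinol centres, the future C6 and C5, as they are in the sugar.

Step 8
Reactants: 13 2-deoxy-L-ribono-1,4-lactone
Product: 14 (4R,5S)-4-(TBS-oxy)-5-(TBS-oxymethyl)oxolan-2-one
Conditions: t-BuMe2SiCl, imidazole, DMF, rt
Reagents that add atoms: tert-butyldimethylsilyl chloride, CC(C)(C)[Si](C)(C)Cl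
Why: Imidazole-promoted silylation protects both hydroxyls as TBS ethers (silyl ether formation), the secondary one later serving as the C6 placeholder.

Step 9
Reactants: 14 bis-TBS lactone
Product: 15 (4R,5S)-4-(TBS-oxy)-5-(TBS-oxymethyl)-2-methyloxolan-2-ol (both anomers)
Conditions: MeLi, THF, −78 °C; aq. NH4Cl
Reagents that add atoms: methyllithium, [Li]C
Why: Addition of MeLi to the lactone at −78 °C stops at the lithium hemiketal (lactone to lactol addition), which brings in the C8 methyl group.

Step 10
Reactants: 15 methyl lactol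
Product: 16 (2S,4R,5S)-2-allyl-4-(TBS-oxy)-5-(TBS-oxymethyl)-2-methyloxolane
Conditions: CH2=CHCH2SiMe3, BF3·OEt2, CH2Cl2, −78 → −40 °C
Reagents that add atoms: allyltrimethylsilane, C=CC[Si](C)(C)C
Why: BF3·OEt2 ionises the hemiketal to a tertiary oxocarbenium ion that is trapped by the allylsilane (Hosomi–Sakurai-type C-glycosylation), attack on the inside face of the envelope cis to the C6 silyloxy group being expected to place the new chain trans to the C5 CH2O arm and so to set C8; any minor epimer would be removed by chromatography.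

Step 11
Reactants: 16 allyl oxolane
Product: 18 2-[(2S,4R,5S)-4-(TBS-oxy)-5-(TBS-oxymethyl)-2-methyloxolan-2-yl]ethan-1-ol, via oxolanylacetaldehyde 17 (not isolated)
Conditions: O3, CH2Cl2/MeOH, −78 °C; then NaBH4, −78 → 0 °C
Reagents that add atoms: ozone, [O-][O+]=O
Why: Ozonolysis cleaves the only alkene present and borohydride reduction of the ozonide and of aldehyde 17 in the same flask should give the two-carbon arm C9–C10 as a primary alcohol.

Step 12
Reactants: 18 primary alcohol
Product: 19 TBDPS ether of 18 (C10–OTBDPS)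
Conditions: t-BuPh2SiCl, imidazole, CH2Cl2, rt
Reagents that add atoms: tert-butyldiphenylsilyl chloride, CC(C)(C)[Si](Cl)(c1ccccc1)c1ccccc1
Why: Silylation of the unhindered primary alcohol with the bulkier, more acid-stable TBDPS group differentiates C10–O from the primary TBS ether on C4.

Step 13
Reactants: 19 tris-silyl ether
Product: 20 [(2S,3R,5S)-3-(TBS-oxy)-5-[2-(TBDPS-oxy)ethyl]-5-methyloxolan-2-yl]methanol
Conditions: camphorsulfonic acid (cat.), MeOH/CH2Cl2, 0 °C
Reagents that add atoms: none
Why: Acid-catalysed methanolysis removes a primary TBS ether much faster than a secondary TBS or a TBDPS ether (selective desilylation), freeing only the C4 hydroxyl.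

Step 14
Reactants: 20 C4 alcohol
Product: 21 fragment 2: [(2S,3R,5S)-3-(TBS-oxy)-5-[2-(TBDPS-oxy)ethyl]-5-methyloxolan-2-yl]methyl trifluoromethanesulfonate
Conditions: Tf2O, 2,6-lutidine, CH2Cl2, −78 °C; used at once
Reagents that add atoms: trifluoromethanesulfonic anhydride, O=S(=O)(OS(=O)(=O)C(F)(F)F)C(F)(F)F
Why: Triflation of the primary alcohol with a hindered pyridine base gives the sulfonate ester, whose ionisation is retarded by the two β-oxygens, so it should survive long enough to be used directly.

Step 15
Reactants: 22 1,3-dithiane; 11 fragment 1 iodide; 21 fragment 2 triflate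
Product: 26 C3 dithiane carrying C1 to C10 plus C13 and C14, via 2-lithio-1,3-dithiane 23 (not isolated), via monoalkyl dithiane 24 (not isolated), via lithiated monoalkyl dithiane 25 (not isolated)
Conditions: 22 (1.1 equiv), n-BuLi, THF, −30 °C; 11 (1.0 equiv), −78 → −20 °C; then t-BuLi (1.0 equiv), HMPA/THF, −78 °C; 21, −78 °C
Reagents that add atoms: none
Why: Deprotonated 1,3-dithiane 23 is a C3 acyl-anion equivalent that displaces iodide from the primary, β-branched C2 of 11 by SN2; the resulting 2-alkyl dithiane 24 is metalated again by t-BuLi in THF/HMPA and the tertiary anion 25 displaces the primary C4 triflate of 21 at −78 °C, so C2–C3 and C3–C4 form in one flask. The closest known reaction type is the Corey–Seebach dithiane alkylation run as a three-component linchpin union. No ring is closed and no stereocentre is created, so there is no mode of closure or controlling element to name; C1, C5, C6 and C8 are carried in unchanged because none of them bears a proton acidic enough to be removed. The selectivity required is substitution over elimination at each electrophile and mono- before bis-alkylation: both leaving groups sit on CH2 groups, the iodide is consumed before the second base is added, and the triflate reacts at a temperature at which the hindered anion is a poor base. Keeping C6 as a silyl ether and C13 as an acetal leaves no carbonyl or acidic C–H for the organolithiums to attack, and C3 emerges as a thioketal that cannot enolise towards the C5–O bond.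

Step 16
Reactants: 26 C3 dithiane with C13 acetal
Product: 27 C13 aldehyde (26 with CH(OMe)2 as CHO)
Conditions: PPTS, acetone/H2O (10:1), 45 °C
Reagents that add atoms: water, O
Why: Acid-catalysed hydrolysis of an acyclic dimethyl acetal is much faster than cleavage of the TBS and TBDPS ethers or of the thioketal, so only the C13 aldehyde should be released.

Step 17
Reactants: 27 C13 aldehyde
Product: 28 terminal alkene (C13H=CH2)
Conditions: Ph3PCH3Br, KN(SiMe3)2, THF, 0 °C
Reagents that add atoms: methyltriphenylphosphonium bromide, C[P+](c1ccccc1)(c1ccccc1)c1ccccc1.[Br-]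
Why: Wittig methylenation of the unhindered aldehyde with the non-stabilised ylide converts C13 into the terminal alkene needed for ring closure, at a stage where no base-sensitive carbonyl is present.

Step 18
Reactants: 28 bis-silyl ether
Product: 29 C6,C10-diol
Conditions: Bu4NF, THF, rt
Reagents that add atoms: none
Why: Fluoride cleaves both silyl ethers (Si–F bond formation) while the molecule still contains only the thioketal, the ether ring and alkenes, so the basic reagent can do no harm.

Step 19
Reactants: 29 C6,C10-diol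
Product: 30 C6 ketone C10 aldehyde
Conditions: Dess–Martin periodinane (2.4 equiv), dry CH2Cl2, 0 °C → rt
Reagents that add atoms: none
Why: Dess–Martin oxidation converts the secondary and the primary alcohol into the C6 ketone and C10 aldehyde without added base, so C5, now α to a carbonyl, is not epimerised and the C8–O bond β to the aldehyde is not eliminated, and under anhydrous conditions the thioketal is not attacked.

Step 20
Reactants: 30 keto aldehyde
Product: 31 C10 homoallylic alcohol carrying the 2-(methoxycarbonyl)allyl unit (both C10 epimers)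
Conditions: methyl 2-(bromomethyl)acrylate, Zn dust, THF/sat. aq. NH4Cl, 0 °C
Reagents that add atoms: methyl 2-(bromomethyl)acrylate, C=C(CBr)C(=O)OC
Why: The allylzinc reagent formed in situ adds through its γ-carbon to the aldehyde in a Barbier reaction far faster than to the hindered ketone at C6, installing C11 and C12 together with the ester and an exo-methylene handle under nearly neutral aqueous conditions.

Step 21
Reactants: 31 homoallylic alcohol
Product: 32 C6,C10-diketone diene
Conditions: Dess–Martin periodinane, dry CH2Cl2, 0 °C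
Reagents that add atoms: none
Why: Dess–Martin oxidation of the carbinol gives the C10 ketone without amine base, which avoids migration of the exo-methylene into conjugation and removes the C10 stereocentre.

Step 22
Reactants: 32 diketone diene
Product: 33 macrocyclic C3 dithiane (12E)
Conditions: second-generation Grubbs catalyst (H2IMes)(PCy3)Cl2Ru=CHPh (15 mol %), 1,4-benzoquinone (cat.), toluene (0.5 mM), 80 °C
Reagents that add atoms: none
Why: Ring-closing olefin metathesis joins the monosubstituted C13 alkene and the 1,1-disubstituted acrylate with loss of ethylene to close the 14-membered ring, the isopropenyl group being too hindered and too close to compete, and the trisubstituted enoate is expected to settle in the E geometry (C14 trans to the ester) that is favoured thermodynamically under reversible metathesis.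

Step 23
Reactants: 33 macrocyclic C3 dithiane
Product: 34 target CNP0163183.4
Conditions: MeI, CaCO3, MeCN/H2O (9:1), 40 °C
Reagents that add atoms: water, O
Why: S-Methylation makes the thioketal a leaving group and water then releases the C3 ketone (alkylative thioketal hydrolysis) under neutral, CaCO3-buffered conditions, so the β-alkoxy ketone never meets a base that could open the oxolanone and the enoate and isopropenyl group are untouched.

Compound list
1 | 3-methylbut-2-enoic acid | CC(C)=CC(=O)O | starting material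
2 | (R)-4-benzyl-1,3-oxazolidin-2-one | O=C1N[C@H](Cc2ccccc2)CO1 | starting material
3 | 3-methylbut-2-enoic pivalic anhydride | CC(C)=CC(=O)OC(=O)C(C)(C)C | intermediate
4 | (R)-4-benzyl-3-(3-methylbut-2-enoyl)-1,3-oxazolidin-2-one | CC(C)=CC(=O)N1[C@H](Cc2ccccc2)COC1=O | intermediate
5 | tert-butyl bromoacetate | CC(C)(C)OC(=O)CBr | starting material
6 | sodium (1Z)-1-[(R)-4-benzyl-2-oxo-1,3-oxazolidin-3-yl]-3-methylbuta-1,3-dien-1-olate | C=C(C)/C=C(\[O-])N1[C@H](Cc2ccccc2)COC1=O.[Na+] | intermediate
7 | tert-butyl (3R)-3-{[(4R)-4-benzyl-2-oxo-1,3-oxazolidin-3-yl]carbonyl}-4-methylpent-4-enoate | C=C(C)[C@H](C(=O)N1[C@H](Cc2ccccc2)COC1=O)CC(=O)OC(C)(C)C | intermediate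
8 | tert-butyl (3R)-3-(hydroxymethyl)-4-methylpent-4-enoate | C=C(C)[C@H](CO)CC(=O)OC(C)(C)C | intermediate
9 | tert-butyl (3R)-3-(iodomethyl)-4-methylpent-4-enoate | C=C(C)[C@H](CI)CC(=O)OC(C)(C)C | intermediate
10 | (3R)-3-(iodomethyl)-4-methylpent-4-enal | C=C(C)[C@H](CI)CC=O | intermediate
11 | fragment 1: (3R)-3-(iodomethyl)-5,5-dimethoxy-2-methylpent-1-ene | C=C(C)[C@H](CI)CC(OC)OC | intermediate
12 | 2-deoxy-L-ribose (open-chain form) | O=CC[C@@H](O)[C@@H](O)CO | starting material
13 | 2-deoxy-L-ribono-1,4-lactone, (4R,5S)-4-hydroxy-5-(hydroxymethyl)oxolan-2-one | OC[C@@H]1OC(=O)C[C@H]1O | intermediate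
14 | (4R,5S)-4-[(tert-butyldimethylsilyl)oxy]-5-{[(tert-butyldimethylsilyl)oxy]methyl}oxolan-2-one | CC(C)(C)[Si](C)(C)OC[C@@H]1OC(=O)C[C@H]1O[Si](C)(C)C(C)(C)C | intermediate
15 | (4R,5S)-4-[(tert-butyldimethylsilyl)oxy]-5-{[(tert-butyldimethylsilyl)oxy]methyl}-2-methyloxolan-2-ol, both anomers | CC(C)(C)[Si](C)(C)OC[C@@H]1OC(C)(O)C[C@H]1O[Si](C)(C)C(C)(C)C | intermediate
16 | (2S,4R,5S)-4-[(tert-butyldimethylsilyl)oxy]-5-{[(tert-butyldimethylsilyl)oxy]methyl}-2-methyl-2-(prop-2-en-1-yl)oxolane | CC(C)(C)[Si](C)(C)OC[C@@H]1O[C@@](C)(CC=C)C[C@H]1O[Si](C)(C)C(C)(C)C | intermediate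
17 | 2-[4-(TBS-oxy)-5-(TBS-oxymethyl)-2-methyloxolan-2-yl]acetaldehyde, ring stereocentres as in 16 | CC(C)(C)[Si](C)(C)OC[C@@H]1O[C@@](C)(CC=O)C[C@H]1O[Si](C)(C)C(C)(C)C | intermediate
18 | 2-[(2S,4R,5S)-4-[(tert-butyldimethylsilyl)oxy]-5-{[(tert-butyldimethylsilyl)oxy]methyl}-2-methyloxolan-2-yl]ethan-1-ol | CC(C)(C)[Si](C)(C)OC[C@@H]1O[C@@](C)(CCO)C[C@H]1O[Si](C)(C)C(C)(C)C | intermediate
19 | tert-butyldiphenylsilyl ether of 18 at the ethanol oxygen, ring stereocentres as in 18 | CC(C)(C)[Si](C)(C)OC[C@@H]1O[C@@](C)(CCO[Si](c2ccccc2)(c2ccccc2)C(C)(C)C)C[C@H]1O[Si](C)(C)C(C)(C)C | intermediate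
20 | [(2S,3R,5S)-3-[(tert-butyldimethylsilyl)oxy]-5-{2-[(tert-butyldiphenylsilyl)oxy]ethyl}-5-methyloxolan-2-yl]methanol | OC[C@@H]1O[C@@](C)(CCO[Si](c2ccccc2)(c2ccccc2)C(C)(C)C)C[C@H]1O[Si](C)(C)C(C)(C)C | intermediate
21 | fragment 2: [(2S,3R,5S)-3-[(tert-butyldimethylsilyl)oxy]-5-{2-[(tert-butyldiphenylsilyl)oxy]ethyl}-5-methyloxolan-2-yl]methyl trifluoromethanesulfonate | FC(F)(F)S(=O)(=O)OC[C@@H]1O[C@@](C)(CCO[Si](c2ccccc2)(c2ccccc2)C(C)(C)C)C[C@H]1O[Si](C)(C)C(C)(C)C | intermediate
22 | 1,3-dithiane | C1CSCSC1 | starting material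
23 | 2-lithio-1,3-dithiane | [Li]C1SCCCS1 | intermediate
24 | 2-[(2S)-2-(2,2-dimethoxyethyl)-3-methylbut-3-en-1-yl]-1,3-dithiane | C=C(C)[C@H](CC1SCCCS1)CC(OC)OC | intermediate
25 | 2-lithio derivative of 24 | C=C(C)[C@H](CC1([Li])SCCCS1)CC(OC)OC | intermediate
26 | 2-[(2S)-2-(2,2-dimethoxyethyl)-3-methylbut-3-en-1-yl]-2-{[(2S,3R,5S)-3-[(tert-butyldimethylsilyl)oxy]-5-{2-[(tert-butyldiphenylsilyl)oxy]ethyl}-5-methyloxolan-2-yl]methyl}-1,3-dithiane (1S,5S,6R,8S) | C=C(C)[C@H](CC1(C[C@@H]2O[C@@](C)(CCO[Si](c3ccccc3)(c3ccccc3)C(C)(C)C)C[C@H]2O[Si](C)(C)C(C)(C)C)SCCCS1)CC(OC)OC | intermediate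
27 | aldehyde: 26 with the dimethoxymethyl group (C13) as CHO (1S,5S,6R,8S) | C=C(C)[C@H](CC1(C[C@@H]2O[C@@](C)(CCO[Si](c3ccccc3)(c3ccccc3)C(C)(C)C)C[C@H]2O[Si](C)(C)C(C)(C)C)SCCCS1)CC=O | intermediate
28 | alkene: 27 with C13HO as C13H=CH2 (1S,5S,6R,8S) | C=C(C)[C@H](CC1(C[C@@H]2O[C@@](C)(CCO[Si](c3ccccc3)(c3ccccc3)C(C)(C)C)C[C@H]2O[Si](C)(C)C(C)(C)C)SCCCS1)CC=C | intermediate
29 | diol: 28 with free hydroxyls at C6 and C10 (1S,5S,6R,8S) | C=C(C)[C@H](CC1(C[C@@H]2O[C@@](C)(CCO)C[C@H]2O)SCCCS1)CC=C | intermediate
30 | keto aldehyde: oxolan-3-one (C6) with a 2-oxoethyl arm (C9–C10) on C8 (1S,5S,8S) | C=C(C)[C@H](CC1(C[C@@H]2O[C@@](C)(CC=O)CC2=O)SCCCS1)CC=C | intermediate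
31 | methyl 4-hydroxy-2-methylidene-5-(oxolanyl)pentanoate formed from 30 at C10, both C10 epimers (1S,5S,8S) | C=C(C)[C@H](CC1(C[C@@H]2O[C@@](C)(CC(O)CC(=C)C(=O)OC)CC2=O)SCCCS1)CC=C | intermediate
32 | C6,C10-diketone with the 2-(methoxycarbonyl)allyl arm on C10 and the but-3-enyl arm on C1 (1S,5S,8S) | C=C(C)[C@H](CC1(C[C@@H]2O[C@@](C)(CC(=O)CC(=C)C(=O)OC)CC2=O)SCCCS1)CC=C | intermediate
33 | macrocyclic 1,3-dithiane at C3 of the target (1S,5S,8S,12E) | C=C(C)[C@H]1C/C=C(/C(=O)OC)CC(=O)C[C@@]2(C)CC(=O)[C@H](CC3(C1)SCCCS3)O2 | intermediate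
34 | CNP0163183.4 (1S,5S,8S,12E) | C=C(C)[C@H]1C/C=C(/C(=O)OC)CC(=O)C[C@@]2(C)CC(=O)[C@H](CC(=O)C1)O2 | target

Total step count: 23 (6 to fragment 1, 8 to fragment 2, the union, 8 after it).
Longest linear sequence: 17 steps (steps 7–23, from 12).

Steps most likely to fail

Step 15. The tertiary dithiane anion 25 may act as a base towards the β-oxygenated triflate (elimination or proton transfer), the triflate may decompose before it is substituted, or the second metalation may be incomplete. Fallback, from 22 and 21 back to 26: the order of the two alkylations is reversed and the sequence is split into two operations, so that the small anion meets the hindered electrophile and the tertiary anion meets the simpler iodide. 2-Lithio-1,3-dithiane 23 (n-BuLi, THF, −30 °C) is treated with triflate 21 at −78 °C, which should give the oxolanylmethyl dithiane F1 after chromatography. F1 is metalated (t-BuLi, HMPA/THF, −78 °C) and alkylated with iodide 11 (−78 → −20 °C) to reach 26.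

Step 22. Ring closure at the 1,1-disubstituted acrylate may be slow, so that oligomerisation, catalyst deactivation by the thioketal sulfur or formation of the wrong alkene geometry takes over. Fallback, from 26 back to 33: the ring is closed by an intramolecular Horner–Wadsworth–Emmons olefination instead.
- NH4F in MeOH (50 °C) should cleave only the primary TBDPS ether to give the C10 alcohol F2.
- Dess–Martin oxidation gives the C10 aldehyde F3.
- MeMgBr (THF, −78 °C) gives the methyl carbinol F4, and a second Dess–Martin oxidation gives the methyl ketone F5.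
- Kinetic enolisation at the methyl group (LiN(SiMe3)2, THF, −78 °C) followed by N-bromosuccinimide gives the bromomethyl ketone F6.
- The sodium salt of trimethyl phosphonoacetate (NaH, THF, 0 °C) is alkylated by F6 to the keto phosphonate F7.
- PPTS in wet acetone frees the C13 aldehyde in the phosphonate aldehyde F8.
- LiCl and i-Pr2NEt in MeCN (1 mM) should close the ring to the macrocyclic silyl ether F9 with the E-enoate.
- HF·pyridine gives the macrocyclic C6 alcohol F10, and Dess–Martin oxidation returns 33.

Step 23. Hydrolysis of the thioketal held in the macrocycle may be slow, leaving the liberated β-alkoxy ketone and the C11 methylene exposed for hours to ring opening by retro-oxa-Michael reaction or to migration of the C12=C13 bond. Fallback, from 32 back to 34: the last two operations are inverted. The more accessible open-chain thioketal of 32 is hydrolysed first (MeI, CaCO3, MeCN/H2O) to the open-chain triketone F11. Ring-closing metathesis of F11 with the same catalyst in toluene is then the final, neutral step to 34.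

Further compounds
F1 | step 15 | 2-{[(2S,3R,5S)-3-[(tert-butyldimethylsilyl)oxy]-5-{2-[(tert-butyldiphenylsilyl)oxy]ethyl}-5-methyloxolan-2-yl]methyl}-1,3-dithiane | S1CCCSC1C[C@@H]1O[C@@](C)(CCO[Si](c2ccccc2)(c2ccccc2)C(C)(C)C)C[C@H]1O[Si](C)(C)C(C)(C)C
F2 | step 22 | C10 alcohol: 26 with the TBDPS ether cleaved | C=C(C)[C@H](CC1(C[C@@H]2O[C@@](C)(CCO)C[C@H]2O[Si](C)(C)C(C)(C)C)SCCCS1)CC(OC)OC
F3 | step 22 | C10 aldehyde from F2 | C=C(C)[C@H](CC1(C[C@@H]2O[C@@](C)(CC=O)C[C@H]2O[Si](C)(C)C(C)(C)C)SCCCS1)CC(OC)OC
F4 | step 22 | methyl carbinol at C10, both epimers | C=C(C)[C@H](CC1(C[C@@H]2O[C@@](C)(CC(C)O)C[C@H]2O[Si](C)(C)C(C)(C)C)SCCCS1)CC(OC)OC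
F5 | step 22 | C10 methyl ketone | C=C(C)[C@H](CC1(C[C@@H]2O[C@@](C)(CC(C)=O)C[C@H]2O[Si](C)(C)C(C)(C)C)SCCCS1)CC(OC)OC
F6 | step 22 | C10 bromomethyl ketone | C=C(C)[C@H](CC1(C[C@@H]2O[C@@](C)(CC(=O)CBr)C[C@H]2O[Si](C)(C)C(C)(C)C)SCCCS1)CC(OC)OC
F7 | step 22 | methyl 2-(dimethoxyphosphoryl)-4-oxo ester at C10–C12 with C13 acetal | C=C(C)[C@H](CC1(C[C@@H]2O[C@@](C)(CC(=O)CC(C(=O)OC)P(=O)(OC)OC)C[C@H]2O[Si](C)(C)C(C)(C)C)SCCCS1)CC(OC)OC
F8 | step 22 | F7 with C13 as the free aldehyde | C=C(C)[C@H](CC1(C[C@@H]2O[C@@](C)(CC(=O)CC(C(=O)OC)P(=O)(OC)OC)C[C@H]2O[Si](C)(C)C(C)(C)C)SCCCS1)CC=O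
F9 | step 22 | macrocyclic C3 dithiane with C6–OTBS and C10 ketone (12E) | C=C(C)[C@H]1C/C=C(/C(=O)OC)CC(=O)C[C@@]2(C)C[C@@H](O[Si](C)(C)C(C)(C)C)[C@H](CC3(C1)SCCCS3)O2
F10 | step 22 | macrocyclic C3 dithiane with free C6–OH (12E) | C=C(C)[C@H]1C/C=C(/C(=O)OC)CC(=O)C[C@@]2(C)C[C@@H](O)[C@H](CC3(C1)SCCCS3)O2
F11 | step 23 | open-chain C3,C6,C10-triketone diene | C=C(C)[C@H](CC(=O)C[C@@H]1O[C@@](C)(CC(=O)CC(=C)C(=O)OC)CC1=O)CC=C
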